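**Plan**
- Retrosynthesis: the O5 protecting group is cut first. Next comes the C2–C1' bond between ring C and the trimethoxyphenyl ring B, then the C6–prenyl bond (traced back to an ether on O5). Last are O1–C2 and C2–C3 of the pyranone and the ether O–C bond, which leads to a symmetric acetophenone.
- Forward: ring A is bought as 2',6'-dihydroxy-4'-methoxyacetophenone. Ring C is closed onto it as a chromone, the five-carbon unit is moved from O5 to C6 by a Claisen shift, and ring B is joined last at C2.
- Enabling feature: the C2 stereocentre of ring C carries the aryl ring β to the C4 carbonyl, so a flat C2=C3–C4=O chromone can accept the aryl group at C2.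
- Stereochemistry: the only stereocentre, C2 (S), is set by a chiral bisphosphine on rhodium in the arylation and is not touched afterwards.

Key step: step 6

Assumption: (S)-MeO-F12-BIPHEP, which is (S)-2,2'-bis[bis(3,4,5-trifluorophenyl)phosphino]-6,6'-dimethoxybiphenyl, is taken to deliver the aryl group to the Re face of C2 (O1 > C3 > H), which corresponds to (2S). This rests on analogy with six-membered cyclic enones; the sense would be checked on the first run and the (R)-ligand used if it proves opposite.

**Step 1**
Reactants: 1 2',6'-dihydroxy-4'-methoxyacetophenone; 2 3-chloro-3-methylbut-1-yne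
Product: 3 1-[2-hydroxy-4-methoxy-6-(2-methylbut-3-yn-2-yloxy)phenyl]ethanone
Conditions: 2 (1.5 equiv), K2CO3 (2 equiv), KI (10 mol%), CuI (5 mol%), acetone, 55 °C
Reagents that add atoms: none
Why: Copper-assisted Williamson-type O-propargylation of a phenol with a tertiary propargylic chloride; the two hydroxyls of 1 are equivalent and, once one is etherified, the other is locked in a hydrogen bond to the acetyl oxygen, so the reaction should stop at the mono-ether.

**Step 2**
Reactants: 3 1-[2-hydroxy-4-methoxy-6-(2-methylbut-3-yn-2-yloxy)phenyl]ethanone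
Product: 5 7-methoxy-5-(2-methylbut-3-yn-2-yloxy)chromen-4-one, via enaminone 4 (not isolated)
Conditions: Me2NCH(OMe)2 (3 equiv), toluene, 80 °C; evaporate; then AcOH, 60 °C
Reagents that add atoms: N,N-dimethylformamide dimethyl acetal, COC(OC)N(C)C
Why: Enaminone condensation of the methyl ketone, then acid-promoted oxa-Michael addition of the only free phenol with loss of dimethylamine, is the standard enaminone route to 3-unsubstituted chromones; 80 °C lies below the onset of the propargyl Claisen shift and acetic acid is too weak to ionise the tertiary ether, so the ether oxygen should end up intact as O5.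

**Step 3**
Reactants: 5 7-methoxy-5-(2-methylbut-3-yn-2-yloxy)chromen-4-one
Product: 6 7-methoxy-5-(2-methylbut-3-en-2-yloxy)chromen-4-one
Conditions: H2 (1 atm), Pd/CaCO3 poisoned with Pb(OAc)2 (Lindlar catalyst), quinoline, EtOAc, rt, stopped after 1 equiv H2
Reagents that add atoms: none
Why: Lindlar semihydrogenation stops a terminal alkyne at the alkene, and the electron-poor, vinylogous-ester C2=C3 bond of the chromone should not be reduced on the poisoned catalyst.

**Step 4**
Reactants: 6 7-methoxy-5-(2-methylbut-3-en-2-yloxy)chromen-4-one
Product: 8 5-hydroxy-7-methoxy-6-(3-methylbut-2-enyl)chromen-4-one, via ortho-dienone 7 (not isolated)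
Conditions: N,N-diethylaniline, 120 °C, argon
Reagents that add atoms: none
Why: Aromatic ortho-Claisen [3,3] rearrangement: of the two ortho carbons of O5 only C6 carries hydrogen (C4a is the ring fusion), the allyl unit is inverted so that the 1,1-dimethylallyl ether emerges as a 3,3-dimethylallyl (prenyl) group, and dienone 7 tautomerises to the chelated phenol; the amine solvent suppresses acid-catalysed ionisation of the tertiary ether.

**Step 5**
Reactants: 8 5-hydroxy-7-methoxy-6-(3-methylbut-2-enyl)chromen-4-one
Product: 9 7-methoxy-5-(methoxymethoxy)-6-(3-methylbut-2-enyl)chromen-4-one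
Conditions: NaH (1.5 equiv), MOMCl (1.5 equiv), DMF, 0 °C → rt
Reagents that add atoms: chloromethyl methyl ether, COCCl
Why: Williamson-type O-alkylation of the sodium phenoxide with the highly reactive chloromethyl ether; irreversible deprotonation by NaH breaks the hydrogen bond to the C4 carbonyl, and the chromone offers no other acidic site under these conditions.

**Step 6**
Reactants: 9 7-methoxy-5-(methoxymethoxy)-6-(3-methylbut-2-enyl)chromen-4-one; 10 3,4,5-trimethoxyphenylboronic acid
Product: 11 (2S)-7-methoxy-5-(methoxymethoxy)-6-(3-methylbut-2-enyl)-2-(3,4,5-trimethoxyphenyl)chroman-4-one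
Conditions: [Rh(OH)(cod)]2 (1.5 mol%), (S)-MeO-F12-BIPHEP (3.3 mol%), 10 (3 equiv), CH2Cl2/H2O (10:1), 20 °C
Reagents that add atoms: none
Why: Transmetalation of 10 to the hydroxorhodium bisphosphine complex gives an aryl–rhodium species (monovalent rhodium), the chromone C2=C3 bond inserts so that the aryl group lands on C2, and the oxa-π-allyl rhodium enolate is protonated by water, which returns the Rh–OH catalyst. The closest known reaction type is the Hayashi–Miyaura asymmetric 1,4-addition of arylboronic acids to cyclic enones, which is established for chromones as a route to 2-arylchroman-4-ones. No ring closes: ring C is already in place and only the C2–C1' bond is made. The new C2 stereocentre is controlled by the axially chiral (S)-bisphosphine on rhodium, which is expected to expose the Re face of C2 (O1 > C3 > H) to the migrating aryl group and so give the (2S) configuration. The step needs 1,4- over 1,2-selectivity and must leave ring C closed; the electron-poor ligand allows reaction at 20 °C without added base, where neither aryl addition to the C4 ketone of 11 nor retro-oxa-Michael racemisation should compete. The MOM ether on O5 keeps the peri oxygen from becoming a phenoxide that would deactivate the enone and bind rhodium, and the unactivated prenyl alkene is not a competent acceptor.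

**Step 7**
Reactants: 11 (2S)-7-methoxy-5-(methoxymethoxy)-6-(3-methylbut-2-enyl)-2-(3,4,5-trimethoxyphenyl)chroman-4-one
Product: 12 artoflavanone
Conditions: HCl (1.25 M in MeOH), 0 °C → rt
Reagents that add atoms: none
Why: Acid-catalysed acetal exchange (MOM ether cleavage) is accelerated at the peri position by the C4 carbonyl, so cold dilute acid should suffice; under these conditions the prenyl alkene should not add the phenol or methanol and ring C should not open, so the C2 configuration is retained.

**Compound list**
1 | 2',6'-dihydroxy-4'-methoxyacetophenone | CC(=O)c1c(O)cc(OC)cc1O | starting material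
2 | 3-chloro-3-methylbut-1-yne | C#CC(C)(C)Cl | starting material
3 | 1-[2-hydroxy-4-methoxy-6-(2-methylbut-3-yn-2-yloxy)phenyl]ethanone | CC(=O)c1c(O)cc(OC)cc1OC(C)(C)C#C | intermediate
4 | (E)-3-(dimethylamino)-1-[2-hydroxy-4-methoxy-6-(2-methylbut-3-yn-2-yloxy)phenyl]prop-2-en-1-one (enaminone, not isolated) | CN(C)/C=C/C(=O)c1c(O)cc(OC)cc1OC(C)(C)C#C | intermediate
5 | 7-methoxy-5-(2-methylbut-3-yn-2-yloxy)chromen-4-one | C#CC(C)(C)Oc1cc(OC)cc2occc(=O)c12 | intermediate
6 | 7-methoxy-5-(2-methylbut-3-en-2-yloxy)chromen-4-one | C=CC(C)(C)Oc1cc(OC)cc2occc(=O)c12 | intermediate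
7 | 7-methoxy-6-(3-methylbut-2-enyl)-6H-chromene-4,5-dione (ortho-dienone, racemic at C6, not isolated) | CC(C)=CCC1C(OC)=CC2=C(C1=O)C(=O)C=CO2 | intermediate
8 | 5-hydroxy-7-methoxy-6-(3-methylbut-2-enyl)chromen-4-one | COc1cc2occc(=O)c2c(O)c1CC=C(C)C | intermediate
9 | 7-methoxy-5-(methoxymethoxy)-6-(3-methylbut-2-enyl)chromen-4-one | COCOc1c(CC=C(C)C)c(OC)cc2occc(=O)c12 | intermediate
10 | 3,4,5-trimethoxyphenylboronic acid | COc1cc(B(O)O)cc(OC)c1OC | starting material
11 | (2S)-7-methoxy-5-(methoxymethoxy)-6-(3-methylbut-2-enyl)-2-(3,4,5-trimethoxyphenyl)chroman-4-one | COCOc1c(CC=C(C)C)c(OC)cc2O[C@H](c3cc(OC)c(OC)c(OC)c3)CC(=O)c12 | intermediate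
12 | artoflavanone, (2S)-5-hydroxy-7-methoxy-6-(3-methylbut-2-enyl)-2-(3,4,5-trimethoxyphenyl)chroman-4-one | COc1cc2c(c(O)c1CC=C(C)C)C(=O)C[C@@H](c1cc(OC)c(OC)c(OC)c1)O2 | target

**Step count**
Total: 7 steps. Longest linear sequence: 7 steps (1 → 12).

**Steps most likely to fail**

Step 6. The electron-rich, peri-substituted chromone may insert slowly, so that protodeboronation of 10 outruns the addition, or the facial selectivity may be insufficient. The fallback sets out from 9 and replaces catalyst control by a resolution. The arylation is run without a chiral ligand ([Rh(OH)(cod)]2, 10, dioxane/H2O, 40 °C) to give the racemic MOM flavanone F1. A Noyori-type asymmetric transfer hydrogenation is then used as a kinetic resolution (RuCl(p-cymene)[(R,R)-TsDPEN], divalent ruthenium, HCO2H/Et3N, EtOAc, rt, stopped near half conversion). It should reduce the (2R)-ketone to the cis-(2R,4R)-flavan-4-ol F2 and leave the (2S)-ketone, which is separated by chromatography. The route is rejoined at 11.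

Step 2. The tertiary propargyl ether may be lost by acid-promoted ionisation or may undergo a thermal propargyl Claisen shift to a chromene while the enaminone is formed and cyclised. The fallback sets out from 1 and closes ring C before the ether exists. Me2NCH(OMe)2 followed by aqueous HCl gives, through the dihydroxy enaminone F3, 5-hydroxy-7-methoxychromone F4. Its chelated 5-hydroxyl is then etherified with 2 (K2CO3, KI, CuI, DMF, 65 °C). The route is rejoined at 5.

Step 7. The freed 5-hydroxyl may add to the prenyl double bond under acid, closing a dimethylchroman ring, or the C2 configuration may erode through reversible opening of ring C. The fallback sets out from 8 and changes the protecting group so that no acid is needed at the end. The phenol is silylated (TBSOTf, 2,6-lutidine, CH2Cl2) to the chromone silyl ether F5. The arylation of step 6 is repeated on it with 10 to give the (2S)-flavanone silyl ether F6. The silicon is removed with Bu4NF buffered by AcOH in THF at 0 °C. The route is rejoined at 12.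

**Further compounds**
F1 | step 6 | racemic 7-methoxy-5-(methoxymethoxy)-6-(3-methylbut-2-enyl)-2-(3,4,5-trimethoxyphenyl)chroman-4-one | COCOc1c(CC=C(C)C)c(OC)cc2OC(c3cc(OC)c(OC)c(OC)c3)CC(=O)c12
F2 | step 6 | (2R,4R)-7-methoxy-5-(methoxymethoxy)-6-(3-methylbut-2-enyl)-2-(3,4,5-trimethoxyphenyl)chroman-4-ol | COCOc1c(CC=C(C)C)c(OC)cc2O[C@@H](c3cc(OC)c(OC)c(OC)c3)C[C@@H](O)c12
F3 | step 2 | (E)-1-(2,6-dihydroxy-4-methoxyphenyl)-3-(dimethylamino)prop-2-en-1-one | CN(C)/C=C/C(=O)c1c(O)cc(OC)cc1O
F4 | step 2 | 5-hydroxy-7-methoxychromen-4-one | COc1cc(O)c2c(c1)occc2=O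
F5 | step 7 | 5-(tert-butyldimethylsilyloxy)-7-methoxy-6-(3-methylbut-2-enyl)chromen-4-one | CC(C)=CCc1c(OC)cc2occc(=O)c2c1O[Si](C)(C)C(C)(C)C
F6 | step 7 | (2S)-5-(tert-butyldimethylsilyloxy)-7-methoxy-6-(3-methylbut-2-enyl)-2-(3,4,5-trimethoxyphenyl)chroman-4-one | COc1cc2O[C@H](c3cc(OC)c(OC)c(OC)c3)CC(=O)c2c(O[Si](C)(C)C(C)(C)C)c1CC=C(C)C
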